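**Plan**

- Numbering (ring carbons in the order of the target SMILES): C1 (O‑angelate), C2 (O‑2‑methylbutanoate), C3H2, C4 (quaternary, Me), C5H, C6 (C=O), C7H=C8(Me), C9H, C10H, C11(Me)2. Rings: cyclobutane C4–C5–C10–C9, cyclohexenone C4–C5–C6–C7–C8–C9, cycloheptane C1–C2–C3–C4–C9–C10–C11.
- Retrosynthesis: cut the two ester C–O bonds, then C5–C10 (cyclobutane, enolate alkylation), then C4–C9 and C7–C8 together (intramolecular Diels–Alder), leaving an open‑chain 2‑silyloxydiene enone.
- Enabling feature: C10–C11(Me)2–C1(O)–C2(O) is the carbon skeleton of pantolactone and, with C3, forms the five‑atom tether between diene terminus C4 and dienophile carbon C9. One cycloaddition therefore closes the six‑ and the seven‑membered ring and leaves a C5=C6 silyl enol ether and a C10 ketone placed for the cyclobutane.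
- Forward: (S)‑pantolactone is extended at C2 (propargylation, then carboalumination to the C4=C5 iodoalkene) and at C10 (propenyl ketone); Stille coupling and enol silylation finish the diene. Six‑ and seven‑membered rings form together (step 11), then the cyclobutane (step 14), then the enone and the two esters.
- Stereochemistry: C1 from (S)‑pantolactone; C2 by chelation‑controlled addition; C4/C9 (cis) and their sense relative to C1/C2 in the Diels–Alder step; C10 by thermodynamic ketone reduction, then inversion in the ring closure, which also fixes C5; the side‑chain centre from (S)‑2‑methylbutanoic anhydride and the Z alkene from angelic acid.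

Key step: step 11

Remark: TBS = tert‑butyldimethylsilyl; "α face" of the seven‑membered ring is the face carrying C9–H (the six‑membered ring lies on the β face); compounds 3, 11, 16, 29 and 31 are taken as commercial.

**Route**

Step 1
Reactants: 1 (S)‑pantolactone
Product: 2 (3S)‑4,4‑dimethyloxolane‑2,3‑diol (lactol; anomer mixture)
Conditions: i‑Bu2AlH (DIBAL‑H, 2.2 equiv), CH2Cl2, −78 °C; aq. potassium sodium tartrate
Reagents that add atoms: none
Why: Partial lactone reduction with DIBAL‑H stops at the lactol because the aluminium hemiacetal survives at −78 °C (the first equivalent only deprotonates the hydroxyl), and the C1 stereocentre is not touched.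

Step 2
Reactants: 2 lactol; 3 propargyl bromide
Product: 5 (3S,4S)‑2,2‑dimethylhept‑6‑yne‑1,3,4‑triol, via allenylindium dibromide 4 (not isolated)
Conditions: In powder, THF/H2O (1:1), rt
Reagents that add atoms: propargyl bromide, C#CCBr
Why: Indium‑mediated Barbier propargylation in water acts on the open hydroxy‑aldehyde form of the lactol; indium chelated between the free α‑hydroxyl and the carbonyl oxygen, and SE2′ attack of the allenylindium on the face away from the tert‑alkyl group, should give the homopropargylic alcohol with the new C2 centre syn to C1–OH (4S).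

Step 3
Reactants: 5 triol
Product: 6 (3S,4S)‑1,3,4‑tris(TBS‑oxy)‑2,2‑dimethylhept‑6‑yne
Conditions: TBSOTf (3.5 equiv), 2,6‑lutidine, CH2Cl2, −78 → 0 °C
Reagents that add atoms: tert‑butyldimethylsilyl triflate, CC(C)(C)[Si](C)(C)OS(=O)(=O)C(F)(F)F
Why: Exhaustive silylation with a silyl triflate and 2,6‑lutidine, reactive enough for the neopentylic C1 hydroxyl, with no stereocentre affected.

Step 4
Reactants: 6 tris‑TBS alkyne
Product: 8 (1E,4S,5S)‑4,5,7‑tris(TBS‑oxy)‑1‑iodo‑2,6,6‑trimethylhept‑1‑ene, via alkenyldimethylalane 7 (not isolated)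
Conditions: Me3Al (2.5 equiv), Cp2ZrCl2 (0.25 equiv), CH2Cl2, 0 °C → rt; then iodine (I2), THF, −30 °C
Reagents that add atoms: trimethylaluminium, C[Al](C)C; iodine, II
Why: Negishi carboalumination adds Me–Al syn across the terminal alkyne with methyl on the internal carbon (C4), and iodinolysis with retention gives the (E)‑iodoalkene whose geometry later places the tether outside and the methyl inside on the diene.

Step 5
Reactants: 8 tris‑TBS iodoalkene
Product: 9 (3S,4S,6E)‑3,4‑bis(TBS‑oxy)‑7‑iodo‑2,2,6‑trimethylhept‑6‑en‑1‑ol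
Conditions: HF·pyridine, pyridine, THF, 0 °C
Reagents that add atoms: none
Why: Selective desilylation, since buffered HF·pyridine cleaves the primary silyl ether much faster than the two flanked secondary ones.

Step 6
Reactants: 9 primary alcohol
Product: 10 (3S,4S,6E)‑3,4‑bis(TBS‑oxy)‑7‑iodo‑2,2,6‑trimethylhept‑6‑enal
Conditions: Dess–Martin periodinane, NaHCO3, CH2Cl2, rt
Reagents that add atoms: none
Why: Dess–Martin oxidation gives an aldehyde that has no α‑hydrogen and so cannot epimerise or enolise.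

Step 7
Reactants: 10 aldehyde; 11 (E)‑1‑bromoprop‑1‑ene
Product: 14 (2E,6S,7S,9E)‑6,7‑bis(TBS‑oxy)‑10‑iodo‑5,5,9‑trimethyldeca‑2,9‑dien‑4‑ol (C4 epimers), via (E)‑prop‑1‑enyllithium 12 (not isolated), via (E)‑prop‑1‑enylmagnesium bromide 13 (not isolated)
Conditions: 11, t‑BuLi (1.95 equiv per 11), Et2O, −78 °C; MgBr2·OEt2; then 10, −78 → −20 °C
Reagents that add atoms: (E)‑1‑bromoprop‑1‑ene, C/C=C/Br
Why: Grignard 1,2‑addition, in which lithium–bromine exchange proceeds with retention of alkene geometry and transmetalation to magnesium gives a nucleophile that adds to the hindered aldehyde without exchanging with the alkenyl iodide; the new carbinol centre is a mixture and is erased in step 8.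

Step 8
Reactants: 14 allylic alcohol
Product: 15 (2E,6S,7S,9E)‑6,7‑bis(TBS‑oxy)‑10‑iodo‑5,5,9‑trimethyldeca‑2,9‑dien‑4‑one
Conditions: Dess–Martin periodinane, NaHCO3, CH2Cl2, rt
Reagents that add atoms: none
Why: Dess–Martin oxidation of the allylic alcohol gives the (E)‑enone under buffered conditions that leave the iodoalkene and the silyl ethers alone.

Step 9
Reactants: 15 iodo enone; 16 tributyl(1‑ethoxyvinyl)stannane
Product: 18 (3E,6S,7S,10E)‑6,7‑bis(TBS‑oxy)‑4,8,8‑trimethyldodeca‑3,10‑diene‑2,9‑dione, via ethoxydiene 17 (not isolated)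
Conditions: PdCl2(PPh3)2 (5 mol %), DMF, 60 °C; then 1 M HCl, THF, 0 °C
Reagents that add atoms: tributyl(1‑ethoxyvinyl)stannane, CCCC[Sn](CCCC)(CCCC)C(=C)OCC; water, O
Why: Stille coupling of the alkenyl iodide proceeds with retention of the C4=C5 geometry, and brief dilute acid hydrolyses the enol ether to the methyl ketone.

Step 10
Reactants: 18 dienedione
Product: 19 (2E,6S,7S,9E)‑6,7,11‑tris(TBS‑oxy)‑5,5,9‑trimethyldodeca‑2,9,11‑trien‑4‑one
Conditions: TBSOTf (1.1 equiv), Et3N, CH2Cl2, −78 → −40 °C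
Reagents that add atoms: tert‑butyldimethylsilyl triflate, CC(C)(C)[Si](C)(C)OS(=O)(=O)C(F)(F)F
Why: Soft enolisation (silyl triflate and amine) of the methyl ketone at its methyl group gives the cross‑conjugated 2‑silyloxydiene, while the C10 ketone has no α‑hydrogen and is shielded by the C11 gem‑dimethyl group.

Step 11
Reactants: 19 silyloxydiene enone
Product: 20 cis‑fused bicyclic ketone silyl enol ether (C4‑Me and C9‑H cis; C8‑Me trans to C10; C1‑OTBS α; C2‑OTBS β)
Conditions: Me2AlCl (1.2 equiv), CH2Cl2, −78 → −20 °C; Et3N then aq. NaHCO3 at −78 °C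
Reagents that add atoms: none
Why: Me2AlCl bound to the C10 ketone lowers the enone LUMO and the 2‑silyloxydiene adds in a concerted but asynchronous [4+2] cycloaddition (C7–C8 leading, C4–C9 following; at the stepwise limit a Mukaiyama–Michael/Michael sequence), the closest known reaction type being Lewis acid‑promoted intramolecular Diels–Alder reactions of 2‑silyloxydienes with tethered enones. The cyclohexene ring closes by the cycloaddition itself and the seven‑membered ring by the C4–C9 bond across the tether C3–C2–C1–C11–C10, whose folding is helped by the C11 gem‑dimethyl group. C4 and C9 come out cis (C4 methyl and C9 hydrogen on one face) from the transition state with the tether carbonyl endo, together with the E geometry of C4=C5 (tether outside, methyl inside); C8 is set trans to C10 by the E enone and is erased later. The diene face used relative to C1 and C2 should follow from a chair‑like tether with both silyl ethers pseudo‑equatorial, because an axial C2 substituent would meet a C11 methyl in a syn‑pentane contact. The step needs endo and facial selectivity plus enough reactivity from a diene whose terminus carries an inside methyl; internal activation by the complexed ketone, the electron‑rich diene and a cold basic quench (which keeps the C5=C6 silyl enol ether) are what should secure them.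

Step 12
Reactants: 20 bicyclic ketone
Product: 21 C10 α‑alcohol of 20 (OH cis to C9‑H and to C1‑OTBS; enol ether intact)
Conditions: Li, NH3 (l)/THF, EtOH (2.2 equiv), −78 °C
Reagents that add atoms: none
Why: Dissolving‑metal reduction of a hindered ketone is thermodynamically controlled and should give the equatorial C10 alcohol on the α face (opposite the six‑membered ring) rather than the axial epimer expected from hydride attack on the exposed face, while the silyl enol ether keeps C6 masked.

Step 13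
Reactants: 21 alcohol
Product: 22 C10 α‑mesylate
Conditions: MsCl, Et3N, CH2Cl2, 0 °C
Reagents that add atoms: methanesulfonyl chloride, CS(=O)(=O)Cl
Why: Mesylation with MsCl/Et3N works on hindered secondary alcohols and keeps the C10 configuration.

Step 14
Reactants: 22 mesylate
Product: 24 tricyclic ketone (cyclobutane C4–C5–C10–C9 closed; C6 ketone; C7H2; C8‑H(Me); bis‑TBS ether), via sulfonium enolate 23 (not isolated)
Conditions: TASF [tris(dimethylamino)sulfonium difluorotrimethylsilicate, 1.1 equiv], THF, −40 °C → rt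
Reagents that add atoms: none
Why: Fluoride frees the regiodefined C5 enolate from the silyl enol ether, and C5 alkylates C10 intramolecularly (4‑exo‑tet SN2, the known route from keto sulfonates to bicyclo[3.1.1]heptanones) from the β face with inversion, so the ring geometry alone sets C5 and C10; O‑alkylation would need a bridgehead alkene and E2 lacks an anti‑periplanar hydrogen.

Step 15
Reactants: 24 tricyclic ketone
Product: 27 tricyclic enone (C7=C8; bis‑TBS ether), via lithium enolate 25 (not isolated), via C7 sulfilimine adduct 26 (not isolated)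
Conditions: LiN(i‑Pr)2 (LDA), THF, −78 °C; then N‑tert‑butylbenzenesulfinimidoyl chloride, −78 °C
Reagents that add atoms: none
Why: Mukaiyama dehydrogenation, in which the ketone can enolise only towards C7 (C5 is a cyclobutane bridgehead), the lithium enolate is sulfenylated at C7 and the adduct loses the sulfenamide by syn‑elimination with the C8 hydrogen to give the C7=C8 enone.

Step 16
Reactants: 27 bis‑TBS enone
Product: 28 tricyclic enone diol (C1‑OH and C2‑OH free)
Conditions: HF·pyridine, THF, 0 °C → rt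
Reagents that add atoms: none
Why: Fluoride desilylation with HF·pyridine frees both secondary hydroxyls under mildly acidic conditions that the enone and the cyclobutane should tolerate.

Step 17
Reactants: 28 diol; 29 (S)‑2‑methylbutanoic anhydride
Product: 30 C2 (S)‑2‑methylbutanoate with free C1‑OH
Conditions: 29 (1.1 equiv), DMAP (cat.), pyridine, CH2Cl2, 0 °C
Reagents that add atoms: (S)‑2‑methylbutanoic anhydride, CC[C@H](C)C(=O)OC(=O)[C@@H](C)CC
Why: DMAP‑catalysed acylation by the anhydride is expected at the C2 hydroxyl because the C1 hydroxyl is neopentylic (next to C11Me2), and the (S) centre of the acyl group is carried in unchanged.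

Step 18
Reactants: 30 mono‑ester; 31 angelic acid
Product: 33 CNP0323606.1 (target), via angelic 2,4,6‑trichlorobenzoic anhydride 32 (not isolated)
Conditions: 31, 2,4,6‑trichlorobenzoyl chloride, Et3N, toluene, rt; then 30, 80 °C
Reagents that add atoms: angelic acid, C/C=C(/C)C(=O)O
Why: Yamaguchi esterification through the mixed anhydride acylates the hindered C1 hydroxyl with retention at C1 and is the usual way to avoid Z‑to‑E isomerisation to the tiglate.

**Compound list**

1 | (S)‑pantolactone | O[C@@H]1C(=O)OCC1(C)C | starting material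
2 | (3S)‑4,4‑dimethyloxolane‑2,3‑diol (anomer mixture) | O[C@@H]1C(O)OCC1(C)C | intermediate
3 | propargyl bromide | C#CCBr | starting material
4 | allenylindium dibromide (not isolated) | C=C=C[In](Br)Br | intermediate
5 | (3S,4S)‑2,2‑dimethylhept‑6‑yne‑1,3,4‑triol | C#CC[C@H](O)[C@@H](O)C(C)(C)CO | intermediate
6 | (3S,4S)‑1,3,4‑tris(TBS‑oxy)‑2,2‑dimethylhept‑6‑yne | C#CC[C@H](O[Si](C)(C)C(C)(C)C)[C@@H](O[Si](C)(C)C(C)(C)C)C(C)(C)CO[Si](C)(C)C(C)(C)C | intermediate
7 | dimethyl[(1E,4S,5S)‑4,5,7‑tris(TBS‑oxy)‑2,6,6‑trimethylhept‑1‑enyl]alane (not isolated) | C[Al](C)/C=C(\C)C[C@H](O[Si](C)(C)C(C)(C)C)[C@@H](O[Si](C)(C)C(C)(C)C)C(C)(C)CO[Si](C)(C)C(C)(C)C | intermediate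
8 | (1E,4S,5S)‑4,5,7‑tris(TBS‑oxy)‑1‑iodo‑2,6,6‑trimethylhept‑1‑ene | I/C=C(\C)C[C@H](O[Si](C)(C)C(C)(C)C)[C@@H](O[Si](C)(C)C(C)(C)C)C(C)(C)CO[Si](C)(C)C(C)(C)C | intermediate
9 | (3S,4S,6E)‑3,4‑bis(TBS‑oxy)‑7‑iodo‑2,2,6‑trimethylhept‑6‑en‑1‑ol | I/C=C(\C)C[C@H](O[Si](C)(C)C(C)(C)C)[C@@H](O[Si](C)(C)C(C)(C)C)C(C)(C)CO | intermediate
10 | (3S,4S,6E)‑3,4‑bis(TBS‑oxy)‑7‑iodo‑2,2,6‑trimethylhept‑6‑enal | I/C=C(\C)C[C@H](O[Si](C)(C)C(C)(C)C)[C@@H](O[Si](C)(C)C(C)(C)C)C(C)(C)C=O | intermediate
11 | (E)‑1‑bromoprop‑1‑ene | C/C=C/Br | starting material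
12 | (E)‑prop‑1‑enyllithium (not isolated) | [Li]/C=C/C | intermediate
13 | (E)‑prop‑1‑enylmagnesium bromide (not isolated) | Br[Mg]/C=C/C | intermediate
14 | (2E,6S,7S,9E)‑6,7‑bis(TBS‑oxy)‑10‑iodo‑5,5,9‑trimethyldeca‑2,9‑dien‑4‑ol (C4 epimers) | I/C=C(\C)C[C@H](O[Si](C)(C)C(C)(C)C)[C@@H](O[Si](C)(C)C(C)(C)C)C(C)(C)C(O)/C=C/C | intermediate
15 | (2E,6S,7S,9E)‑6,7‑bis(TBS‑oxy)‑10‑iodo‑5,5,9‑trimethyldeca‑2,9‑dien‑4‑one | I/C=C(\C)C[C@H](O[Si](C)(C)C(C)(C)C)[C@@H](O[Si](C)(C)C(C)(C)C)C(C)(C)C(=O)/C=C/C | intermediate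
16 | tributyl(1‑ethoxyvinyl)stannane | CCCC[Sn](CCCC)(CCCC)C(=C)OCC | starting material
17 | (2E,6S,7S,9E)‑6,7‑bis(TBS‑oxy)‑11‑ethoxy‑5,5,9‑trimethyldodeca‑2,9,11‑trien‑4‑one (not isolated) | C=C(OCC)/C=C(\C)C[C@H](O[Si](C)(C)C(C)(C)C)[C@@H](O[Si](C)(C)C(C)(C)C)C(C)(C)C(=O)/C=C/C | intermediate
18 | (3E,6S,7S,10E)‑6,7‑bis(TBS‑oxy)‑4,8,8‑trimethyldodeca‑3,10‑diene‑2,9‑dione | CC(=O)/C=C(\C)C[C@H](O[Si](C)(C)C(C)(C)C)[C@@H](O[Si](C)(C)C(C)(C)C)C(C)(C)C(=O)/C=C/C | intermediate
19 | (2E,6S,7S,9E)‑6,7,11‑tris(TBS‑oxy)‑5,5,9‑trimethyldodeca‑2,9,11‑trien‑4‑one (Diels–Alder precursor) | C=C(O[Si](C)(C)C(C)(C)C)/C=C(\C)C[C@H](O[Si](C)(C)C(C)(C)C)[C@@H](O[Si](C)(C)C(C)(C)C)C(C)(C)C(=O)/C=C/C | intermediate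
20 | cis‑fused bicyclo[5.4.0]undecenone: C10 ketone, C5=C6 TBS enol ether, C4‑Me cis to C9‑H, C8‑Me trans to C10, C1‑OTBS α, C2‑OTBS β | CC(C)(C)[Si](C)(C)O[C@@H]1[C@@H](O[Si](C)(C)C(C)(C)C)C[C@@]2(C)C=C(O[Si](C)(C)C(C)(C)C)C[C@H](C)[C@H]2C(=O)C1(C)C | intermediate
21 | C10 α‑alcohol of 20 (OH cis to C9‑H) | CC(C)(C)[Si](C)(C)O[C@@H]1[C@@H](O[Si](C)(C)C(C)(C)C)C[C@@]2(C)C=C(O[Si](C)(C)C(C)(C)C)C[C@H](C)[C@H]2[C@H](O)C1(C)C | intermediate
22 | C10 α‑mesylate of 21 | CC(C)(C)[Si](C)(C)O[C@@H]1[C@@H](O[Si](C)(C)C(C)(C)C)C[C@@]2(C)C=C(O[Si](C)(C)C(C)(C)C)C[C@H](C)[C@H]2[C@H](OS(C)(=O)=O)C1(C)C | intermediate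
23 | tris(dimethylamino)sulfonium C5=C6 enolate of the mesylate (not isolated) | CC(C)(C)[Si](C)(C)O[C@@H]1[C@@H](O[Si](C)(C)C(C)(C)C)C[C@@]2(C)C=C([O-])C[C@H](C)[C@H]2[C@H](OS(C)(=O)=O)C1(C)C.CN(C)[S+](N(C)C)N(C)C | intermediate
24 | tricyclic ketone: cyclobutane closed, C6 ketone, C8‑H(Me), C1/C2 bis‑TBS ether | CC(C)(C)[Si](C)(C)O[C@@H]1[C@@H](O[Si](C)(C)C(C)(C)C)C[C@@]2(C)[C@@H]3C(=O)C[C@H](C)[C@H]2[C@@H]3C1(C)C | intermediate
25 | C6=C7 lithium enolate of 24 (not isolated) | CC(C)(C)[Si](C)(C)O[C@@H]1[C@@H](O[Si](C)(C)C(C)(C)C)C[C@@]2(C)[C@@H]3C(O[Li])=C[C@H](C)[C@H]2[C@@H]3C1(C)C | intermediate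
26 | C7 S‑phenyl‑N‑tert‑butylsulfilimine adduct of 24 (not isolated) | CC(C)(C)[Si](C)(C)O[C@@H]1[C@@H](O[Si](C)(C)C(C)(C)C)C[C@@]2(C)[C@@H]3C(=O)C(S(=NC(C)(C)C)c4ccccc4)[C@H](C)[C@H]2[C@@H]3C1(C)C | intermediate
27 | tricyclic C7=C8 enone, C1/C2 bis‑TBS ether | CC(C)(C)[Si](C)(C)O[C@@H]1[C@@H](O[Si](C)(C)C(C)(C)C)C[C@@]2(C)[C@@H]3C(=O)C=C(C)[C@H]2[C@@H]3C1(C)C | intermediate
28 | tricyclic enone C1,C2‑diol | O[C@@H]1[C@@H](O)C[C@@]2(C)[C@@H]3C(=O)C=C(C)[C@H]2[C@@H]3C1(C)C | intermediate
29 | (S)‑2‑methylbutanoic anhydride | CC[C@H](C)C(=O)OC(=O)[C@@H](C)CC | starting material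
30 | tricyclic enone C2 (S)‑2‑methylbutanoate, C1‑OH free | O[C@@H]1[C@@H](OC(=O)[C@@H](C)CC)C[C@@]2(C)[C@@H]3C(=O)C=C(C)[C@H]2[C@@H]3C1(C)C | intermediate
31 | angelic acid [(Z)‑2‑methylbut‑2‑enoic acid] | C/C=C(/C)C(=O)O | starting material
32 | angelic 2,4,6‑trichlorobenzoic anhydride (not isolated) | C/C=C(/C)C(=O)OC(=O)c1c(Cl)cc(Cl)cc1Cl | intermediate
33 | CNP0323606.1 (C1 angelate, C2 (S)‑2‑methylbutanoate) | C/C=C(/C)C(=O)O[C@@H]1[C@@H](OC(=O)[C@@H](C)CC)C[C@@]2(C)[C@@H]3C(=O)C=C(C)[C@H]2[C@@H]3C1(C)C | target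

**Count and risks**

Total: 18 steps. Longest linear sequence: 18 steps, from (S)‑pantolactone (1).

Steps most likely to fail:

Step 11 (cycloaddition). The inside methyl at C4 disfavours the s‑cis diene, so addition may be slow. While it waits, the Lewis acid may protodesilylate or isomerise the dienol ether, and a more stepwise course could erode endo or facial selectivity. The fallback sets out from dione 18 and forms the same two bonds by an anion‑accelerated route that does not need a neutral s‑cis diene. LiN(SiMe3)2 in THF at −78 °C gives the cross‑conjugated lithium dienolate F1. On warming, its C7 adds to C8 and the resulting C9 enolate adds to C4 (intramolecular double Michael addition) to give the bicyclic C5=C6 lithium enolate F2. Trapping on oxygen with TBSCl/HMPA comes back to the route at 20.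

Step 14 (cyclobutane closure). Displacement at the neopentylic C10 may be slow, and the six‑membered ring must adopt a conformer with the C4 and C8 methyls syn‑diaxial. Proton transfer could then scramble the enolate towards C7, or the enolate could simply be protonated. The fallback sets out from mesylate 22 and closes the ring from an enone enolate instead. TBAF/AcOH hydrolyses the enol ether to the ketone mesylate F3. IBX in DMSO at 70 °C can dehydrogenate only towards C7–C8 (C4 is quaternary) and gives the enone mesylate F4, in which allylic strain with the C8 methyl holds C10 pseudo‑axial. LiN(i‑Pr)2 then forms the only available α′‑enolate (C5), which alkylates C10 and comes back to the route at 27, skipping 24.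

Step 12 (C10 reduction). Electron‑transfer reduction may not discriminate well, or may favour the axial β‑alcohol, whose sulfonate lies on the same side as C5 and cannot be displaced. The fallback sets out from 20 and separates reduction from stereocontrol. LiAlH4 in Et2O at −78 °C delivers hydride from the exposed α face to give the C10‑epimeric axial alcohol F5. Meerwein–Ponndorf–Verley/Oppenauer equilibration (Al(OiPr)3, i‑PrOH, catalytic acetone, toluene, 80 °C) should then move the mixture to the equatorial epimer, coming back to the route at 21.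

**Further compounds**

F1 | step 11 | cross‑conjugated lithium dienolate of 18 | C=C(O[Li])/C=C(\C)C[C@H](O[Si](C)(C)C(C)(C)C)[C@@H](O[Si](C)(C)C(C)(C)C)C(C)(C)C(=O)/C=C/C
F2 | step 11 | bicyclic C5=C6 lithium enolate (lithium analogue of 20) | CC(C)(C)[Si](C)(C)O[C@@H]1[C@@H](O[Si](C)(C)C(C)(C)C)C[C@@]2(C)C=C(O[Li])C[C@H](C)[C@H]2C(=O)C1(C)C
F3 | step 14 | bicyclic C6 ketone C10 α‑mesylate | CC(C)(C)[Si](C)(C)O[C@@H]1[C@@H](O[Si](C)(C)C(C)(C)C)C[C@@]2(C)CC(=O)C[C@H](C)[C@H]2[C@H](OS(C)(=O)=O)C1(C)C
F4 | step 14 | bicyclic C7=C8 enone C10 α‑mesylate | CC(C)(C)[Si](C)(C)O[C@@H]1[C@@H](O[Si](C)(C)C(C)(C)C)C[C@@]2(C)CC(=O)C=C(C)[C@H]2[C@H](OS(C)(=O)=O)C1(C)C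
F5 | step 12 | C10 β‑alcohol (C10 epimer of 21) | CC(C)(C)[Si](C)(C)O[C@@H]1[C@@H](O[Si](C)(C)C(C)(C)C)C[C@@]2(C)C=C(O[Si](C)(C)C(C)(C)C)C[C@H](C)[C@H]2[C@@H](O)C1(C)C
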